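**Conventions.** Drimane numbering is used for the decalin: ring A is C1–C5 and C10, ring B is C5–C10, C11 is the methylene on C9 and C12 the methyl on C8. The oxygenated ring is ring C, numbered C1'–C6': C1' carries C11, C2' is the epoxide CH, C3' the ketone carbon, C4' carries CH2OH, C5' is the olefinic CH and C6' the carbinol. The target is the (4R,5R,9S,10R,1'S,2'S,6'R) isomer: 4α-CH2OH, 4β-CH3, 5α-H, 10β-CH3, C11 β on C9, and the C6' hydroxyl anti to the epoxide oxygen. TIPS = triisopropylsilyl; Ar = 5-methoxy-2-(triisopropylsilyloxy)-4-[(triisopropylsilyloxy)methyl]phenyl.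

**Assumption.** In step 15, L-(+)-diisopropyl tartrate is taken as the antipode that steers the peroxide to the C2' face giving the (1'R,2'S) epoxide 20; if the sense proves opposite, D-(−)-diisopropyl tartrate is used with nothing else changed.

## The problem

Epoxypholamin A (22) joins a trans-fused drimane decalin, through the C11 methylene, to the fully substituted oxirane carbon C1' of an epoxycyclohexenone. The decalin holds four contiguous stereocentres, two of them quaternary (C4, C10). At C4 a methyl and a hydroxymethyl group, alike in size, must be told apart, and the C7=C8 alkene must not slip to C8=C9 or to the exocyclic position. Within the decalin one centre can dictate the others, but C11 insulates ring C, so C1' and C2' cannot be controlled by C9 or C10 and need a reagent. Once the epoxide exists, it and the C1' substituent are the only handles on C6'. The epoxy enone with its γ-hydroxyl and the two allylic alcohols tolerate neither strong base, nucleophiles nor strong acid, and acid would also move the C7=C8 alkene, so ring C should be unveiled last from a sturdy precursor. Two features make a short route possible. Rings A and B map atom for atom onto an all-E farnesyl chain in which C4 is the terminal alkene carbon, its E-methyl is the future CH2OH, and C10 and C8 carry the chain methyls. Ring C has the carbon and oxygen pattern of a 4-methoxyphenol with a hydroxymethyl group next to the methoxy carbon.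

## Retrosynthesis

**Ring C (22 ⇐ 21 ⇐ 20 ⇐ 19 ⇐ 18).** The C3' carbonyl is masked as a dimethyl ketal (21), the C6'–H bond is removed (20), the two epoxide C–O bonds are removed (19), and the dienone ketal 19 is traced to phenol 18. An arene brings all six ring carbons, both oxygens and the CH2OH in one piece, whereas building ring C by annulation would need several C–C bonds next to a quaternary epoxide carbon. The monoketal 19 tells the two carbonyls and the two alkenes apart: C6' is the only ketone, and C2' is the only unsubstituted β-carbon. The forward steps must deliver a regioselective dearomatisation (free phenol at C6', methyl ether at C3'), a reagent-controlled choice of face at C1'/C2', and hydride delivery to C6' from the epoxide face.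

**Adjusting the decalin (18 ⇐ 17 ⇐ 16 ⇐ 14).** The three silyl ethers are put back (17) and a hydroxyl is added at C3 through xanthate 16, giving 14. The extra oxygen costs two steps but is the trace of an epoxide, which is what makes the decalin accessible enantioselectively. The forward reactions are a radical deoxygenation of a hindered secondary alcohol and a fluoride desilylation.

**Rings A and B (14 ⇐ 13).** The C4–C5 and C9–C10 bonds are cut, opening both rings to the aryl epoxy-farnesane 13. Compared with stepwise ring construction, this cut sets C4, C5, C9 and C10 together, and it distinguishes CH3 from CH2O at C4 through alkene geometry rather than on a preformed ring. The precursor is an open chain with one stereogenic unit. The forward reaction must open the epoxide at C4, fold chair–chair, and end by proton loss toward C7.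

**The initiating epoxide (13 ⇐ 12 ⇐ 11 ⇐ 10).** The silyl ether is removed (12), the epoxide is traced to the E allylic alcohol 11, and the C12–O bond to the unoxidised aryl farnesane 10. Epoxidation of an allylic alcohol gives the absolute configuration from a catalytic reagent, and the E-methyl of the terminal alkene is the position that allylic oxidation prefers. The forward steps need site selectivity among three trisubstituted alkenes.

**Arene to chain (10 ⇐ 6 + 8).** The C1'–C11 bond is cut to aryl bromide 6 and farnesyl bromide 8. This is the only C–C bond between two bought skeletons. The forward reaction is an aryllithium alkylation at a primary allylic carbon with the E alkenes kept intact.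

**Building blocks (6 ⇐ 5 ⇐ 3 ⇐ 2 ⇐ 1; 8 ⇐ 7).** The hydroxymethyl carbon of 6 is cut back to 2-bromo-4-methoxyphenol 1, which already has the bromine ortho to the phenol and the methoxy group para to it. The forward formylation must go ortho to the methoxy group and para to bromine. Bromide 8 comes from farnesol 7.

## Roads not taken

**Alternative 1:** Robinson annulation onto ring A. The cut is at C9–C10 and C5=C6. The ring A ketone A2 is activated by condensation with enantiopure 1-phenylethylamine and adds through C10 to C9 of the acetal enone A3; base-mediated aldol condensation then closes ring B to enone A1.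
- Merits: the C10 quaternary centre is set by a well-known chiral-amine Michael addition, and the C7 oxygen of A1 marks where the C7=C8 alkene must go. The alkene position is therefore settled by construction. In this respect Alternative 1 is better than the chosen plan, which relies on the partition of a cation in step 10.
- Weak points: A3 carries a β-substituent and an α-methyl group, outside the comfortable scope of this Michael addition, so rate and C9 selectivity are not secured. C5 still has to be set by reducing the enone. C4 in A1 is a spiro centre with two like CH2O arms, so the CH3/CH2OH distinction is postponed to a preformed ring. Ring C must still be attached through C11.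
- Comparison: the chosen plan sets C4 by alkene geometry and all four decalin centres in step 10 (13 to 14), and brings ring C along as an arene.

**Alternative 2:** Intramolecular Diels–Alder closure of both rings. The cut is at C5–C10 and C8–C9. The silyloxy trienal A5 cyclises under a chiral oxazaborolidinium triflimide (B-o-tolyl, from α,α-diphenylprolinol) to the trans-fused aldehyde A4.
- Merits: C5, C9 and C10 are set in one catalytic enantioselective step, and the silyl enol ether at C6=C7 again marks C7, which is as good as Alternative 1 for alkene placement.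
- Weak points: the dienophile carbon C10 is fully substituted, so the cycloaddition must build a quaternary centre from a β,β-disubstituted enal, which is slow. Catalyst control over the tethered transition state (endo or exo, and face) is uncertain. C4 is again an undifferentiated spiro acetonide, and the C11 aldehyde must later be joined to ring C and deoxygenated.
- Comparison: the number of centres set per step is similar, but the chosen plan also fixes C4 and needs no later bond to ring C beyond the one made in step 6.

**Alternative 3:** Open-chain threo epoxide, then ring-closing metathesis of ring C. The cut is the C4'=C5' bond. The second-generation Grubbs catalyst joins the vinyl group on C6' and the methylene on C4' of the epoxy enone A7 with loss of ethylene, giving the tris(silyl) ether A6 of the target.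
- Merits: the anti relation between the C6' oxygen and the epoxide is fixed in open-chain chemistry before the ring exists. This is better than the chosen plan, where the same relation depends on the facial course of a late reduction (step 16).
- Weak points: A7 needs a quaternary epoxide carbon flanked by two stereocentres built in acyclic form on an already complete decalin. The metathesis must form a trisubstituted enone alkene from an α-methylene ketone next to an epoxide. The decalin problem, including C4, is left unsolved.
- Comparison: against the stereochemical advantage at C6', the chosen plan offers a ring C that is bought as an arene and carried inert through the route until step 14 (18 to 19), and far fewer C–C bonds.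

Key step: step 10

## Route

Step 1
Reactants: 1 2-bromo-4-methoxyphenol
Product: 2 2-bromo-4-methoxyphenyl acetate
Conditions: Ac2O, pyridine, DMAP (cat.), CH2Cl2, 0 °C → rt
Reagents that add atoms: acetic anhydride, CC(=O)OC(C)=O
Why: Phenol O-acylation; the acetate mutes the phenol oxygen so that the next electrophilic substitution is steered by the methoxy group.

Step 2
Reactants: 2 2-bromo-4-methoxyphenyl acetate
Product: 3 5-acetoxy-4-bromo-2-methoxybenzaldehyde
Conditions: Cl2CHOMe, TiCl4, CH2Cl2, 0 °C; aqueous HCl work-up
Reagents that add atoms: dichloromethyl methyl ether, COC(Cl)Cl; water, O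
Why: Rieche formylation (electrophilic aromatic substitution); of the two positions ortho to OMe, one is wedged between OMe and Br, the other is open and also para to Br, so the formyl group should enter there; hydrolysis on work-up releases the aldehyde.

Step 3
Reactants: 3 5-acetoxy-4-bromo-2-methoxybenzaldehyde
Product: 5 2-bromo-5-(hydroxymethyl)-4-methoxyphenol, via benzylic alcohol acetate 4 (not isolated)
Conditions: NaBH4, MeOH, 0 °C; then K2CO3 (cat.), rt
Reagents that add atoms: none
Why: Borohydride reduction of the aryl aldehyde leaves the aryl bromide alone; carbonate-catalysed methanolysis of the phenyl acetate then frees the phenol in the same flask.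

Step 4
Reactants: 5 2-bromo-5-(hydroxymethyl)-4-methoxyphenol
Product: 6 1-bromo-5-methoxy-2-(triisopropylsilyloxy)-4-[(triisopropylsilyloxy)methyl]benzene
Conditions: TIPSCl, imidazole, DMF, rt → 40 °C
Reagents that add atoms: chlorotriisopropylsilane, CC(C)[Si](Cl)(C(C)C)C(C)C
Why: Silyl chloride–imidazole silylation of both hydroxyls; TIPS is chosen because it survives organolithium and Lewis acid, and because its bulk on the phenol oxygen later keeps that oxygen from capturing the C8 cation.

Step 5
Reactants: 7 (2E,6E)-farnesol
Product: 8 (2E,6E)-farnesyl bromide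
Conditions: PBr3, Et2O, −10 → 0 °C
Reagents that add atoms: phosphorus tribromide, BrP(Br)Br
Why: Conversion of a primary allylic alcohol into the bromide at low temperature, which keeps the E geometry and avoids allylic transposition.

Step 6
Reactants: 6 1-bromo-5-methoxy-2-(triisopropylsilyloxy)-4-[(triisopropylsilyloxy)methyl]benzene; 8 (2E,6E)-farnesyl bromide
Product: 10 1-[(2E,6E)-3,7,11-trimethyldodeca-2,6,10-trienyl]-5-methoxy-2-(triisopropylsilyloxy)-4-[(triisopropylsilyloxy)methyl]benzene (aryl farnesane), via aryllithium 9 (not isolated)
Conditions: n-BuLi, THF, −78 °C; then 8, −78 → −40 °C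
Reagents that add atoms: none
Why: Bromine–lithium exchange followed by SN2 alkylation at the primary allylic carbon (the γ-carbon is blocked by its methyl and chain substituents); the mixture is held at −78 °C because the 1,3 O→C silyl shift of an ortho-lithiated aryl silyl ether is slow for the hindered TIPS group at that temperature.

Step 7
Reactants: 10 aryl farnesane
Product: 11 (2E,6E,10E)-12-Ar-2,6,10-trimethyldodeca-2,6,10-trien-1-ol (E allylic alcohol at the chain terminus)
Conditions: SeO2 (cat.), t-BuOOH, salicylic acid (cat.), CH2Cl2, 0 °C → rt, stopped at partial conversion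
Reagents that add atoms: tert-butyl hydroperoxide, CC(C)(C)OO
Why: SeO2-catalysed allylic oxidation (ene reaction, then [2,3]-sigmatropic shift) with the hydroperoxide as terminal oxidant; it selects the E-methyl of the terminal, least hindered trisubstituted alkene and gives the E allylic alcohol.

Step 8
Reactants: 11 E allylic alcohol
Product: 12 [(2S,3S)-3-[(3E,7E)-9-Ar-3,7-dimethylnona-3,7-dienyl]-2-methyloxiran-2-yl]methanol
Conditions: Ti(OiPr)4 (cat.), L-(+)-diethyl tartrate (cat.), t-BuOOH, 4 Å MS, CH2Cl2, −20 °C
Reagents that add atoms: tert-butyl hydroperoxide, CC(C)(C)OO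
Why: Sharpless asymmetric epoxidation; only the alkene of the allylic alcohol reacts, and the L-(+)-tartrate complex delivers oxygen to the face that gives the (2S,3S) epoxide, that is C3 (S) and C4 (S) in drimane numbering, with CH2OH trans to the chain.

Step 9
Reactants: 12 (2S,3S) epoxy alcohol
Product: 13 (2S,3S)-3-[(3E,7E)-9-Ar-3,7-dimethylnona-3,7-dienyl]-2-methyl-2-[(triisopropylsilyloxy)methyl]oxirane (tris-TIPS aryl epoxy-farnesane)
Conditions: TIPSCl, imidazole, DMAP (cat.), DMF, rt
Reagents that add atoms: chlorotriisopropylsilane, CC(C)[Si](Cl)(C(C)C)C(C)C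
Why: Silylation under non-acidic conditions leaves the epoxide intact; the bulky ether removes the free hydroxyl, which would bind aluminium and steer epoxide opening to the wrong carbon.

Step 10
Reactants: 13 tris-TIPS aryl epoxy-farnesane
Product: 14 (3S,4R,5R,9S,10R)-3β-hydroxy-4α-[(triisopropylsilyloxy)methyl]-4β-methyl-drim-7-ene carrying Ar on C11 (trans-decalin, 5α-H, 10β-CH3, C11 β on C9)
Conditions: MeAlCl2 (hexanes), CH2Cl2, −78 °C; Et3N, then aqueous NaHCO3
Reagents that add atoms: none
Why: MeAlCl2 binds the epoxide oxygen and the C4–O bond ionises at the tertiary carbon while C5 of the C5=C10 alkene attacks C4 from the side opposite the leaving oxygen, C9 of the C8=C9 alkene then attacks the C10 cation, and the C8 cation loses the axial C7 proton; the closest known reaction type is the Lewis-acid-promoted cyclisation of epoxy polyenes, of which a silyloxymethyl group on the initiating carbon is a known but less common variant. Ring A closes 6-endo with respect to the C5=C10 alkene and ring B 6-endo with respect to the C8=C9 alkene, both through a chair–chair array that the two E alkenes impose. C3 keeps the S configuration of the epoxide and its oxygen ends up equatorial (3β). C4 is formed with inversion, so the group trans to the chain on the epoxide, CH2OTIPS, becomes equatorial (4α) and the methyl axial (4β). C5 and C10 result from anti addition across the E C5=C10 alkene (5α-H, 10β-CH3, trans fusion) and C9 carries C11 equatorial (β) because the C8=C9 alkene is E; the enantiopure epoxide fixes the absolute sense of all four new centres. The step needs opening at C4 and not 5-exo attack on C3: C4 is the only tertiary centre, and the bulky silyl ether cannot chelate aluminium together with the epoxide oxygen, which would favour the C3 mode. It needs proton loss toward C7: the axial C7–H lies parallel to the empty orbital at C8 and is more accessible than the tertiary C9–H flanked by C10 and C11, and the low temperature disfavours later alkene migration. It needs the arene to stay out: the TIPS group shields the phenol oxygen from the C8 cation, and attack by C2' would have to close a strained five-membered ring.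

Step 11
Reactants: 14 3β-hydroxy drimenyl arene
Product: 16 O-(3β-drimenyl) S-methyl dithiocarbonate of 14 (xanthate at C3, all else unchanged), via sodium xanthate 15 (not isolated)
Conditions: NaH, imidazole (cat.), CS2, THF, 0 °C → rt; then MeI
Reagents that add atoms: carbon disulfide, S=C=S; iodomethane, CI
Why: Xanthate formation (alkoxide addition to CS2, then S-methylation); the small reagents reach the hindered 3β-hydroxyl, and CS2 is present while the alkoxide forms so that it is trapped before the neighbouring silyl group can migrate.

Step 12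
Reactants: 16 C3 xanthate
Product: 17 (4R,5R,9S,10R)-4α-[(triisopropylsilyloxy)methyl]-4β-methyl-drim-7-ene carrying Ar on C11 (3-deoxy compound)
Conditions: Bu3SnH, AIBN (cat.), toluene, 100 °C
Reagents that add atoms: none
Why: Barton–McCombie radical deoxygenation; the secondary C3 radical is reduced by the stannane, no stereocentre remains at C3, and the alkenes are too remote for radical cyclisation.

Step 13
Reactants: 17 3-deoxy tris-TIPS compound
Product: 18 2-{[(1S,4aR,5R,8aR)-5-(hydroxymethyl)-2,5,8a-trimethyl-1,4,4a,5,6,7,8,8a-octahydronaphthalen-1-yl]methyl}-5-(hydroxymethyl)-4-methoxyphenol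
Conditions: TBAF, THF, rt → 50 °C, under argon
Reagents that add atoms: none
Why: Fluoride desilylation removes the aryl, benzylic and neopentyl silyl ethers together; air is excluded because the electron-rich phenoxide oxidises easily.

Step 14
Reactants: 18 triol phenol
Product: 19 2-{[(1S,4aR,5R,8aR)-5-(hydroxymethyl)-2,5,8a-trimethyl-1,4,4a,5,6,7,8,8a-octahydronaphthalen-1-yl]methyl}-5-(hydroxymethyl)-4,4-dimethoxycyclohexa-2,5-dien-1-one
Conditions: PhI(OAc)2, MeOH, 0 °C
Reagents that add atoms: methanol, CO
Why: Oxidative dearomatisation of a 4-methoxyphenol with a hypervalent iodine reagent; methanol adds para to the phenol oxygen, so C6' becomes the only ketone and C3' the ketal, and the primary alcohols are not oxidised under these conditions.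

Step 15
Reactants: 19 dienone dimethyl ketal
Product: 20 (1'R,2'S)-1',2'-epoxide of 19, i.e. (1R,6S)-1-(decalinylmethyl)-4-(hydroxymethyl)-5,5-dimethoxy-7-oxabicyclo[4.1.0]hept-3-en-2-one with the decalin of 18
Conditions: Ph3COOH, NaHMDS, L-(+)-diisopropyl tartrate, 4 Å MS, toluene, −78 → −50 °C
Reagents that add atoms: trityl hydroperoxide, OOC(c1ccccc1)(c1ccccc1)c1ccccc1
Why: Tartrate-mediated nucleophilic epoxidation (conjugate addition of the hydroperoxide anion, then ring closure), directed by the sodium alkoxide of the C4' hydroxymethyl group across the ketal carbon to C2', which is also the only unsubstituted β-carbon; the face, and with it C1' and C2', is set by the tartrate because the decalin is too remote to bias it.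

Step 16
Reactants: 20 epoxy enone ketal
Product: 21 (1'S,2'S,6'R) epoxy alcohol ketal, i.e. (1S,2R,6S)-1-(decalinylmethyl)-4-(hydroxymethyl)-5,5-dimethoxy-7-oxabicyclo[4.1.0]hept-3-en-2-ol, hydroxyl anti to the epoxide oxygen
Conditions: NaBH4, CeCl3·7H2O, MeOH, −78 °C
Reagents that add atoms: none
Why: Luche 1,2-reduction of the enone carbonyl; hydride is expected from the epoxide face because the C11–decalin substituent on C1' covers the opposite face and the cation can bridge the carbonyl and epoxide oxygens, which puts the new hydroxyl anti to the epoxide (6'R); the ketal keeps C3' out of play.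

Step 17
Reactants: 21 epoxy alcohol ketal
Product: 22 Epoxypholamin A, (1S,5R,6S)-5-hydroxy-3-(hydroxymethyl)-6-{[(1S,4aR,5R,8aR)-5-(hydroxymethyl)-2,5,8a-trimethyl-1,4,4a,5,6,7,8,8a-octahydronaphthalen-1-yl]methyl}-7-oxabicyclo[4.1.0]hept-3-en-2-one
Conditions: aqueous HF (48%), MeCN, 0 °C → rt
Reagents that add atoms: water, O
Why: Acid hydrolysis of an allylic dimethyl ketal unveils the enone; dilute aqueous HF in acetonitrile is enough for an allylic ketal and should leave the epoxide, the allylic alcohols and the C7=C8 alkene untouched.

## Compound list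

1 | 2-bromo-4-methoxyphenol | COc1ccc(O)c(Br)c1 | starting material
2 | 2-bromo-4-methoxyphenyl acetate | COc1ccc(OC(C)=O)c(Br)c1 | intermediate
3 | 5-acetoxy-4-bromo-2-methoxybenzaldehyde | COc1cc(Br)c(OC(C)=O)cc1C=O | intermediate
4 | 2-bromo-5-(hydroxymethyl)-4-methoxyphenyl acetate (not isolated) | COc1cc(Br)c(OC(C)=O)cc1CO | intermediate
5 | 2-bromo-5-(hydroxymethyl)-4-methoxyphenol | COc1cc(Br)c(O)cc1CO | intermediate
6 | 1-bromo-5-methoxy-2-(triisopropylsilyloxy)-4-[(triisopropylsilyloxy)methyl]benzene | COc1cc(Br)c(O[Si](C(C)C)(C(C)C)C(C)C)cc1CO[Si](C(C)C)(C(C)C)C(C)C | intermediate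
7 | (2E,6E)-farnesol | CC(C)=CCC/C(C)=C/CC/C(C)=C/CO | starting material
8 | (2E,6E)-farnesyl bromide | CC(C)=CCC/C(C)=C/CC/C(C)=C/CBr | intermediate
9 | 5-methoxy-2-(triisopropylsilyloxy)-4-[(triisopropylsilyloxy)methyl]phenyllithium (not isolated) | COc1cc([Li])c(O[Si](C(C)C)(C(C)C)C(C)C)cc1CO[Si](C(C)C)(C(C)C)C(C)C | intermediate
10 | aryl (2E,6E)-farnesane, bis-TIPS ether | CC(C)[Si](C(C)C)(C(C)C)Oc1cc(CO[Si](C(C)C)(C(C)C)C(C)C)c(OC)cc1C/C=C(\C)CC/C=C(\C)CCC=C(C)C | intermediate
11 | (2E,6E,10E)-12-Ar-2,6,10-trimethyldodeca-2,6,10-trien-1-ol | CC(C)[Si](C(C)C)(C(C)C)Oc1cc(CO[Si](C(C)C)(C(C)C)C(C)C)c(OC)cc1C/C=C(\C)CC/C=C(\C)CC/C=C(\C)CO | intermediate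
12 | (2S,3S) epoxy alcohol | CC(C)[Si](C(C)C)(C(C)C)Oc1cc(CO[Si](C(C)C)(C(C)C)C(C)C)c(OC)cc1C/C=C(\C)CC/C=C(\C)CC[C@@H]1O[C@@]1(C)CO | intermediate
13 | tris-TIPS aryl (2S,3S)-epoxy-farnesane (key-step precursor) | CC(C)[Si](C(C)C)(C(C)C)Oc1cc(CO[Si](C(C)C)(C(C)C)C(C)C)c(OC)cc1C/C=C(\C)CC/C=C(\C)CC[C@@H]1O[C@@]1(C)CO[Si](C(C)C)(C(C)C)C(C)C | intermediate
14 | (3S,4R,5R,9S,10R)-3β-hydroxy drimenyl arene (key-step product) | CC1=CC[C@H]2[C@](C)(CO[Si](C(C)C)(C(C)C)C(C)C)[C@@H](O)CC[C@]2(C)[C@H]1Cc1cc(OC)c(CO[Si](C(C)C)(C(C)C)C(C)C)cc1O[Si](C(C)C)(C(C)C)C(C)C | intermediate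
15 | sodium C3 xanthate of 14 (not isolated) | CC1=CC[C@H]2[C@](C)(CO[Si](C(C)C)(C(C)C)C(C)C)[C@@H](OC(=S)[S-])CC[C@]2(C)[C@H]1Cc1cc(OC)c(CO[Si](C(C)C)(C(C)C)C(C)C)cc1O[Si](C(C)C)(C(C)C)C(C)C.[Na+] | intermediate
16 | C3 S-methyl xanthate of 14 | CC1=CC[C@H]2[C@](C)(CO[Si](C(C)C)(C(C)C)C(C)C)[C@@H](OC(=S)SC)CC[C@]2(C)[C@H]1Cc1cc(OC)c(CO[Si](C(C)C)(C(C)C)C(C)C)cc1O[Si](C(C)C)(C(C)C)C(C)C | intermediate
17 | (4R,5R,9S,10R) 3-deoxy drimenyl arene, tris-TIPS ether | CC1=CC[C@H]2[C@](C)(CO[Si](C(C)C)(C(C)C)C(C)C)CCC[C@]2(C)[C@H]1Cc1cc(OC)c(CO[Si](C(C)C)(C(C)C)C(C)C)cc1O[Si](C(C)C)(C(C)C)C(C)C | intermediate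
18 | drimenylmethyl 5-(hydroxymethyl)-4-methoxyphenol (triol) | CC1=CC[C@H]2[C@](C)(CO)CCC[C@]2(C)[C@H]1Cc1cc(OC)c(CO)cc1O | intermediate
19 | dienone dimethyl ketal | CC1=CC[C@H]2[C@](C)(CO)CCC[C@]2(C)[C@H]1CC1=CC(OC)(OC)C(CO)=CC1=O | intermediate
20 | (1'R,2'S) epoxy enone ketal | CC1=CC[C@H]2[C@](C)(CO)CCC[C@]2(C)[C@H]1C[C@@]12O[C@@H]1C(OC)(OC)C(CO)=CC2=O | intermediate
21 | (1'S,2'S,6'R) epoxy alcohol ketal | CC1=CC[C@H]2[C@](C)(CO)CCC[C@]2(C)[C@H]1C[C@@]12O[C@@H]1C(OC)(OC)C(CO)=C[C@H]2O | intermediate
22 | Epoxypholamin A | CC1=CC[C@H]2[C@](C)(CO)CCC[C@]2(C)[C@H]1C[C@@]12O[C@@H]1C(=O)C(CO)=C[C@H]2O | target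

## Step count and least certain steps

Total: 17 steps. Longest linear sequence: 16 steps (steps 1–4 and 6–17, from 1).

**Step 10 (key step).** The C8 cation may lose a proton from C12 or C9 instead of C7. In addition, the silyloxymethyl group slows ionisation at C4, so an interrupted cascade or a hydride shift at the epoxide can compete.
Fallback: give up kinetic control of the termination. The cyclisation of 13 is run as before and the 3β-hydroxy-drim-8(12)-enyl arene F1, the exocyclic alkene isomer, is taken on together with 14. RhCl3·3H2O (cat.) in EtOH at 70 °C should move the exocyclic alkene into the ring through the accessible C7 methylene rather than the shielded tertiary C9–H. The fallback sets out from 13 and comes back at 14.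

**Step 15.** Face selection may be poor or of the wrong sense. The sense of tartrate induction is assumed, and the second sodium alkoxide (from the neopentyl alcohol) may disturb the aggregate that carries the peroxide.
Fallback: abandon induction. From 19, alkaline hydrogen peroxide (H2O2, K2CO3, THF–MeOH, 0 °C) should epoxidise the same alkene without face control, giving 20 and the (1'S,2'R) epoxide diastereomer F2. The decalin makes these diastereomers, so they are separated by chromatography, and the route resumes at 20.

**Step 16.** Hydride may attack anti to the epoxide oxygen, the usual course for cyclic epoxy ketones, which would put the C6' hydroxyl on the wrong face.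
Fallback: invert instead of direct. From 20, the same reduction is accepted as it falls and the 6'-epimeric epoxy alcohol F3 is taken on. Mitsunobu reaction (4-nitrobenzoic acid, PPh3, DIAD, toluene, 0 °C → rt) inverts the allylic C6' carbinol and also esterifies the primary allylic hydroxyl, giving the bis(4-nitrobenzoate) F4. Methanolysis (K2CO3, MeOH, 0 °C) removes both esters and returns to the route at 21.

**Step 7.** Oxidation may spread to the internal alkenes or to the doubly activated C11 methylene, or run on past the alcohol, on a substrate that already contains the arene.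
Fallback: move the oxidation to the bare terpene and couple last. From 7:
- Ac2O–pyridine gives (2E,6E)-farnesyl acetate F5.
- SeO2 (cat.)–t-BuOOH gives (2E,6E,10E)-12-hydroxyfarnesyl acetate F6.
- Sharpless epoxidation with L-(+)-diethyl tartrate gives the (10S,11S)-epoxy alcohol F7.
- TIPSCl–imidazole gives the silyl ether F8.
- K2CO3–MeOH gives the allylic alcohol F9.
- CBr4–PPh3 gives the allylic bromide F10.
- Alkylation of aryllithium 9 (from 6, as in step 6) with F10 gives 13 directly.

The fallback comes back at 13 and bypasses 10–12.

**Step 6.** A 1,3 O→C silyl shift in the ortho-lithiated aryl silyl ether, or slow alkylation of the hindered aryllithium, may erode the coupling.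
Fallback: avoid the aryl anion. From 6, Miyaura borylation (B2pin2, Pd(dppf)Cl2, KOAc, dioxane, 80 °C) gives the aryl pinacol boronate F11. Suzuki–Miyaura coupling of F11 with 8 (Pd(PPh3)4, K2CO3, THF–H2O, 60 °C) should proceed through the π-allyl complex at the less substituted terminus and return to the route at 10.

## Further compounds

F1 | step 10 | (3S,4R,5R,9S,10R)-3β-hydroxy-drim-8(12)-enyl arene, exocyclic alkene isomer of 14 | C=C1CC[C@H]2[C@](C)(CO[Si](C(C)C)(C(C)C)C(C)C)[C@@H](O)CC[C@]2(C)[C@H]1Cc1cc(OC)c(CO[Si](C(C)C)(C(C)C)C(C)C)cc1O[Si](C(C)C)(C(C)C)C(C)C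
F2 | step 15 | (1'S,2'R) epoxy enone ketal, epoxide diastereomer of 20 | CC1=CC[C@H]2[C@](C)(CO)CCC[C@]2(C)[C@H]1C[C@]12O[C@H]1C(OC)(OC)C(CO)=CC2=O
F3 | step 16 | (1'S,2'S,6'S) epoxy alcohol ketal, 6'-epimer of 21 | CC1=CC[C@H]2[C@](C)(CO)CCC[C@]2(C)[C@H]1C[C@@]12O[C@@H]1C(OC)(OC)C(CO)=C[C@@H]2O
F4 | step 16 | bis(4-nitrobenzoate) of 21 at the C6' oxygen and the C4' hydroxymethyl oxygen | CC1=CC[C@H]2[C@](C)(CO)CCC[C@]2(C)[C@H]1C[C@@]12O[C@@H]1C(OC)(OC)C(COC(=O)c3ccc(cc3)[N+](=O)[O-])=C[C@H]2OC(=O)c1ccc(cc1)[N+](=O)[O-]
F5 | step 7 | (2E,6E)-farnesyl acetate | CC(C)=CCC/C(C)=C/CC/C(C)=C/COC(C)=O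
F6 | step 7 | (2E,6E,10E)-12-hydroxyfarnesyl acetate | OC/C(C)=C/CC/C(C)=C/CC/C(C)=C/COC(C)=O
F7 | step 7 | (2E,6E,10S,11S)-10,11-epoxy-12-hydroxyfarnesyl acetate | OC[C@]1(C)O[C@H]1CC/C(C)=C/CC/C(C)=C/COC(C)=O
F8 | step 7 | (2E,6E,10S,11S)-10,11-epoxy-12-(triisopropylsilyloxy)farnesyl acetate | CC(C)[Si](C(C)C)(C(C)C)OC[C@]1(C)O[C@H]1CC/C(C)=C/CC/C(C)=C/COC(C)=O
F9 | step 7 | (2E,6E,10S,11S)-10,11-epoxy-12-(triisopropylsilyloxy)farnesol | CC(C)[Si](C(C)C)(C(C)C)OC[C@]1(C)O[C@H]1CC/C(C)=C/CC/C(C)=C/CO
F10 | step 7 | (2E,6E,10S,11S)-10,11-epoxy-12-(triisopropylsilyloxy)farnesyl bromide | CC(C)[Si](C(C)C)(C(C)C)OC[C@]1(C)O[C@H]1CC/C(C)=C/CC/C(C)=C/CBr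
F11 | step 6 | 2-[5-methoxy-2-(triisopropylsilyloxy)-4-[(triisopropylsilyloxy)methyl]phenyl]-4,4,5,5-tetramethyl-1,3,2-dioxaborolane | COc1cc(B2OC(C)(C)C(C)(C)O2)c(O[Si](C(C)C)(C(C)C)C(C)C)cc1CO[Si](C(C)C)(C(C)C)C(C)C
A1 | alternative 1 | bicyclic enone: C7 ketone, C5=C6 alkene, C4 spiro acetonide, C8 methyl, C9 dimethyl acetal | C[C@@H]1C(=O)C=C2C3(COC(C)(C)OC3)CCC[C@]2(C)[C@H]1C(OC)OC
A2 | alternative 1 | 3,3,8-trimethyl-2,4-dioxaspiro[5.5]undecan-7-one (ring A ketone) | CC1CCCC2(COC(C)(C)OC2)C1=O
A3 | alternative 1 | (E)-5,5-dimethoxy-3-methylpent-3-en-2-one (acetal enone) | COC(OC)/C=C(\C)C(C)=O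
A4 | alternative 2 | trans-fused bicyclic aldehyde with C6=C7 tert-butyldimethylsilyl enol ether | C[C@H]1C(O[Si](C)(C)C(C)(C)C)=C[C@H]2C3(COC(C)(C)OC3)CCC[C@]2(C)[C@H]1C=O
A5 | alternative 2 | silyloxy trienal with C4 spiro acetonide (E enal, E,Z silyloxy diene) | O=C/C=C(\C)CCCC1(COC(C)(C)OC1)/C=C/C(O[Si](C)(C)C(C)(C)C)=C/C
A6 | alternative 3 | tris(tert-butyldimethylsilyl) ether of 22 | CC1=CC[C@H]2[C@](C)(CO[Si](C)(C)C(C)(C)C)CCC[C@]2(C)[C@H]1C[C@@]12O[C@@H]1C(=O)C(CO[Si](C)(C)C(C)(C)C)=C[C@H]2O[Si](C)(C)C(C)(C)C
A7 | alternative 3 | open-chain threo epoxy enone with vinyl group on C6' and methylene on C4' | CC1=CC[C@H]2[C@](C)(CO[Si](C)(C)C(C)(C)C)CCC[C@]2(C)[C@H]1C[C@]1(O[C@@H]1C(=O)C(=C)CO[Si](C)(C)C(C)(C)C)[C@@H](C=C)O[Si](C)(C)C(C)(C)C
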